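Remarks on the chemistry, made once: locants O1, C2, C3, C4, C5 are those of the oxolane of the target, C6 is the exocyclic carbon on C3 and C7 the benzylic carbon on C4; these locants are used for every intermediate. Compounds 1, 3, 6, 10 and 20 are taken as purchasable. The C3 configuration produced by the C–H insertion itself is not relied on; it is set by equilibration in the second operation of step 8.

## Analysis of the target

Agastinol (22) is a 2,3,4-trisubstituted oxolane: C2 carries a 4-hydroxy-3-methoxyphenyl ring, C3 carries C6H2 esterified with 4-hydroxybenzoic acid, C4 carries the C7H2 link to a second 4-hydroxy-3-methoxyphenyl ring, and C5 is a CH2 group. The three stereocentres are contiguous and (2R,3S,4S). The C2 aryl group is trans to the C3 side chain, and that side chain is cis to the C4 benzyl group, so aryl and benzyl lie on opposite faces and the ring is not the all-trans, lowest-energy arrangement. The sensitive points are the C2–O1 bond (a cyclic, 4-oxygenated benzylic ether that ionises with acid and can be hydrogenolysed), three phenols, and the benzoate ester, which rules out strongly basic or nucleophilic steps late in the route. The difficulty is stereochemical rather than skeletal: three adjacent centres on a flexible five-membered ring with one cis contact, no ring substituent that can direct a reagent, and two nearly identical arenes that must be told apart. The plan rests on C2: its C–H bond is flanked by O1 and by an electron-rich aryl ring, which makes it the most hydridic C–H of an open-chain ArCH2–O–C5 ether, and it lies 1,5 to C3. A carbene at C3 can therefore close the ring by forming C2–C3, with C4 as the only stereocentre that must exist beforehand.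

## Retrosynthetic reasoning

22 to 21: the two O–benzyl bonds are cut last. The phenol on the C2 aryl ring has to stay an alkyl ether through the carbene step so that C2–H remains electron-rich, and the phenol of the benzoate has to be masked during esterification. Both ethers can be removed together under neutral conditions that leave the ester and the stereocentres alone.

21 to 19 and 20: the C6–O bond to the carboxylate is cut. The forward reaction must esterify a primary alcohol in the presence of a free phenol. This is done by activating the alcohol rather than the acid, so that only the carboxylate of 20 acts as nucleophile.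

19 to 17: C6 is traced back to a carboxylate carbon and the free phenol to its sulfonate. The ester at C3 is what makes both the carbene chemistry and the adjustment of C3 possible, and the sulfonate is the group that distinguishes the two arenes during ring closure.

17 to 15 (key disconnection): the C2–C3 bond is cut, opening the oxolane to a benzyl ether with a diazo group on C3. No other ring bond can be made by inserting into a C–H bond activated by both oxygen and an electron-rich arene. The cut also removes two stereocentres at once and leaves a precursor with C4 as its only stereocentre. The forward reaction has to choose the C2–H bond over hydride migration from C4 and over attack on the C7 arene, place the aryl group trans to the C4 substituent, and leave C3 in a form that can be equilibrated.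

15 to 12: the diazo group is traced back to the C3 methylene of a simple ester. The ester must be activated as an acyl derivative for the transfer, and the conditions must not touch C4 or the sulfonate.

12 to 9 and 11: the O1–C2 bond is cut. The ring oxygen is joined to the benzylic carbon intermolecularly and early, as an ordinary benzyl ether made from hydroxy ester 9 and trichloroacetimidate 11. The forward reaction must etherify a γ-hydroxy ester without letting it close to the lactone, which is why acid catalysis and a bulky ester are used.

9 to 8, then to 5 and 6: the C3–C4 bond is cut. Alkylating the enolate of imide 5 with bromoacetate 6 sets C4 under auxiliary control and brings in C3 and C6 at the right oxidation level. Reductive removal of the auxiliary turns the imide carbonyl into C5.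

5 to 2 and 3, 2 to 1, and 11 to 10: these are an N-acylation of auxiliary 3, a phenol sulfonylation of acid 1, and imidate formation from alcohol 10.

## Alternatives that were turned down

Alternative 1: Both C4–C5 and C2–C3 are cut, leading back to the cis-dioxolane A1. A1 is the formaldehyde acetal of an erythro diol with the aryl group on one carbinol carbon and an (E)-3-arylprop-1-enyl chain on the other. In the forward direction a tin-based Lewis acid would open the acetal to an O1=C5 oxocarbenium ion. A chair 2-oxonia-Cope shift would then pass the chirality of the diol to C4 while forming C4–C5, and the resulting enol and aryl-substituted oxocarbenium ion would recombine in an aldol-type closure to aldehyde A2.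
- For: two C–C bonds, the ring and all three stereocentres in one operation; an aldehyde one reduction away from the C6 alcohol; acetate protection that avoids a final hydrogenolysis. On bonds formed per step it is stronger than the carbene route.
- Against: A1 needs two defined oxygenated stereocentres and a geometrically pure alkene, where the chosen route needs one centre. A Lewis acid can ionise the benzylic C2–O bond instead of the acetal C5–O bond when the arene is electron-rich, and the acetate that suppresses this also weakens the cation on which the closing step depends. The formyl group must finish cis to the C4 substituent in a β-alkoxy aldehyde that epimerises and eliminates readily.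
- Comparison: the chosen strategy gives up the cascade but closes the ring under neutral conditions on a substrate with one preset centre, and keeps C3 as an ester, where epimerisation can be managed.

Alternative 2: The ring is cut at C2–C3 and O1–C5. A chiral zerovalent palladium catalyst would ionise a cyano-bearing silyl allyl acetate to a cyano-trimethylenemethane complex, and a [3+2] cycloaddition onto aldehyde A3 would give the 4-methylene oxolane nitrile A4 with C2 and C3 set.
- For: convergent; chirality from a catalyst; the ring in one step from a cheap aldehyde. On these three points it is stronger than the chosen route.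
- Against: A4 has neither the C7 aryl group nor the C4 stereocentre. Both would have to come from hydroboration of the exocyclic alkene and a B-alkyl Suzuki coupling, with the face of addition controlled only by the small substituent on C3. The C3–H of A4 is both allylic and α to the nitrile, so migration of the double bond into conjugation would erase C3. The nitrile needs two reductions to reach C6H2OH. Aldehydes are also less willing acceptors than electron-poor alkenes in this cycloaddition.
- Comparison: the chosen route sets C4 first, with an auxiliary of predictable sense, and then uses it as the controlling element instead of leaving it as the last and least controlled centre.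

Alternative 3: C3–C4 and the C7–aryl bond are cut, giving iodide A5 (an allyl ether with C2 preset, iodine on C3 and the benzoate already in place) and aryl bromide A6. A bipyridine-ligated nickel catalyst under reductive conditions would generate the C3 radical, which closes 5-exo onto the allyl group; the C7 radical is then captured at nickel and arylated to give A7, one hydrogenolysis from the target.
- For: the shortest route, two C–C bonds in one step, and no redox or esterification after ring closure. It is clearly stronger on step economy.
- Against: C3 in A5 has oxygen on both neighbouring carbons (O1 on C2, the ester oxygen on C6), so two-electron reduction of the iodide by the metal reductant or low-valent nickel invites β-elimination. C3 and C4 are formed together in a radical closure controlled by C2 alone, and the preference of such radicals for the 3,4-cis ring is weak. Once formed, C3 has no acidifying group and a wrong epimer cannot be corrected. A5 also needs its own enantioselective entry to C2.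
- Comparison: the chosen route is longer after ring closure, but each centre has an identifiable control element and C3 remains correctable.

Key step: step 8

## Route

Step 1
Reactants: 1 3-(4-hydroxy-3-methoxyphenyl)propanoic acid
Product: 2 3-{3-methoxy-4-[(4-methylbenzenesulfonyl)oxy]phenyl}propanoic acid
Conditions: TsCl (1.3 equiv), NaOH (3 equiv), THF–H2O, 0 °C → rt; then aq. HCl to pH 2
Reagents that add atoms: 4-methylbenzenesulfonyl chloride, Cc1ccc(cc1)S(=O)(=O)Cl
Why: Schotten–Baumann sulfonylation; the phenoxide is the better nucleophile and any mixed carboxylic–sulfonic anhydride is hydrolysed back in the aqueous base, so only the aryl tosylate should remain; a tosylate is preferred to a mesylate because it has no acidic α-hydrogens for the amide bases of steps 3 and 7.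

Step 2
Reactants: 2 3-{3-methoxy-4-[(4-methylbenzenesulfonyl)oxy]phenyl}propanoic acid; 3 (4R)-4-benzyl-1,3-oxazolidin-2-one
Product: 5 (4R)-4-benzyl-3-(3-{3-methoxy-4-[(4-methylbenzenesulfonyl)oxy]phenyl}propanoyl)-1,3-oxazolidin-2-one, via mixed pivalic anhydride 4 (not isolated)
Conditions: PivCl (1.1 equiv), Et3N (2.5 equiv), THF, −20 °C; then 3, LiCl (1.1 equiv), −20 °C → rt
Reagents that add atoms: none
Why: N-acylation of an oxazolidinone through a mixed anhydride, which is attacked at the unhindered acyl carbon; no strong base is needed, so the aryl tosylate should be untouched.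

Step 3
Reactants: 5 (4R)-4-benzyl-3-(3-{3-methoxy-4-[(4-methylbenzenesulfonyl)oxy]phenyl}propanoyl)-1,3-oxazolidin-2-one; 6 tert-butyl bromoacetate
Product: 8 tert-butyl (3S)-4-[(4R)-4-benzyl-2-oxo-1,3-oxazolidin-3-yl]-3-{3-methoxy-4-[(4-methylbenzenesulfonyl)oxy]benzyl}-4-oxobutanoate, via sodium Z-enolate 7 (not isolated)
Conditions: NaN(SiMe3)2 (1.1 equiv), THF, −78 °C, 45 min; then 6 (2.5 equiv), −78 → −40 °C
Reagents that add atoms: none
Why: Evans asymmetric alkylation; the chelated Z-enolate is alkylated on the face opposite the benzyl group of the auxiliary, which with the (R)-auxiliary should give the (S) centre that becomes C4; the step also forms C3–C4 and brings in C3 and C6.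

Step 4
Reactants: 8 tert-butyl (3S)-4-[(4R)-4-benzyl-2-oxo-1,3-oxazolidin-3-yl]-3-{3-methoxy-4-[(4-methylbenzenesulfonyl)oxy]benzyl}-4-oxobutanoate
Product: 9 tert-butyl (3S)-4-hydroxy-3-{3-methoxy-4-[(4-methylbenzenesulfonyl)oxy]benzyl}butanoate
Conditions: LiBH4 (1.5 equiv), THF, 0 °C; aq. NH4Cl quench at 0 °C
Reagents that add atoms: none
Why: Reductive removal of the auxiliary; LiBH4 reduces the activated exocyclic imide carbonyl (which becomes C5) but not a tert-butyl ester or an aryl sulfonate at 0 °C, the bulky ester resists lactonisation by the intermediate alkoxide, and auxiliary 3 is recovered.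

Step 5
Reactants: 10 [4-(benzyloxy)-3-methoxyphenyl]methanol
Product: 11 4-(benzyloxy)-3-methoxybenzyl 2,2,2-trichloroacetimidate
Conditions: Cl3CCN (1.5 equiv), DBU (0.1 equiv), CH2Cl2, 0 °C; filtered through Et3N-deactivated silica and used at once
Reagents that add atoms: trichloroacetonitrile, N#CC(Cl)(Cl)Cl
Why: Base-catalysed addition of a benzylic alcohol to trichloroacetonitrile, the standard preparation of benzyl trichloroacetimidates; the electron-rich imidate is acid-labile and is therefore not stored.

Step 6
Reactants: 9 tert-butyl (3S)-4-hydroxy-3-{3-methoxy-4-[(4-methylbenzenesulfonyl)oxy]benzyl}butanoate; 11 4-(benzyloxy)-3-methoxybenzyl 2,2,2-trichloroacetimidate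
Product: 12 tert-butyl (3S)-4-{[4-(benzyloxy)-3-methoxybenzyl]oxy}-3-{3-methoxy-4-[(4-methylbenzenesulfonyl)oxy]benzyl}butanoate
Conditions: 11 (1.6 equiv), (+)-camphor-10-sulfonic acid (0.1 equiv), CH2Cl2, 0 °C → rt
Reagents that add atoms: none
Why: Acid-catalysed trichloroacetimidate benzylation as used for 4-methoxybenzyl ethers; the 4-alkoxybenzyl cation forms under catalysis mild enough to leave the tert-butyl ester intact, whereas a Williamson alkylation would send the alkoxide of 9 to the lactone; this step makes the O1–C2 bond.

Step 7
Reactants: 12 tert-butyl (3S)-4-{[4-(benzyloxy)-3-methoxybenzyl]oxy}-3-{3-methoxy-4-[(4-methylbenzenesulfonyl)oxy]benzyl}butanoate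
Product: 15 tert-butyl (3S)-4-{[4-(benzyloxy)-3-methoxybenzyl]oxy}-2-diazo-3-{3-methoxy-4-[(4-methylbenzenesulfonyl)oxy]benzyl}butanoate, via lithium enolate 13 (not isolated), via trifluoroacetyl ester 14 (not isolated)
Conditions: LiN(SiMe3)2 (1.2 equiv), THF, −78 °C; CF3CO2CH2CF3 (1.3 equiv), −78 °C; aq. NH4Cl; then p-ABSA (1.5 equiv), Et3N (1.5 equiv), H2O (1 equiv), MeCN, rt
Reagents that add atoms: 4-acetamidobenzenesulfonyl azide, CC(=O)Nc1ccc(cc1)S(=O)(=O)N=[N+]=[N-]
Why: Deacylative diazo transfer; a simple ester is not acidic enough for direct transfer, so its enolate is C-trifluoroacetylated and the activated methine then accepts the diazo group with loss of the trifluoroacetyl group as the N-acylsulfonamide; C4 is never acidified and the tosylate offers no proton to the amide base.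

Step 8
Reactants: 15 tert-butyl (3S)-4-{[4-(benzyloxy)-3-methoxybenzyl]oxy}-2-diazo-3-{3-methoxy-4-[(4-methylbenzenesulfonyl)oxy]benzyl}butanoate
Product: 17 tert-butyl (2R,3R,4S)-2-[4-(benzyloxy)-3-methoxyphenyl]-4-{3-methoxy-4-[(4-methylbenzenesulfonyl)oxy]benzyl}oxolane-3-carboxylate, via C3-epimeric insertion product 16 (not isolated)
Conditions: Rh2(S-PTTL)4 (1 mol %), CH2Cl2, −78 → −20 °C, 15 added over 2 h; concentrate; then KOtBu (0.3 equiv), tBuOH–THF, 0 °C → rt
Reagents that add atoms: none
Why: Rh2(S-PTTL)4, dirhodium tetrakis[N-phthaloyl-(S)-tert-leucinate], a carboxylate complex of divalent rhodium, removes N2 from 15 to give an electrophilic rhodium carbene at C3. The carbene inserts into one of the two C2–H bonds of the ArCH2–O group in a concerted event with hydride-transfer character, forming C2–C3; the closest known reaction type is the dirhodium carboxylate-catalysed 1,5 C–H insertion of α-alkyl-α-diazo esters next to an ether oxygen, which gives oxolane-3-carboxylates. The oxolane closes by C–C bond formation in a 1,5 sense through a six-centre, chair-like array that includes the migrating hydrogen. C2 is set under control of C4: with the C7 substituent and the C2 aryl group both pseudo-equatorial in that array, the 2,4-trans ring should result. C3 is set in the second operation, where catalytic alkoxide equilibrates the ester through its enolate towards the epimer trans to the C2 aryl group, which in a 2,4-trans ring places it cis to the smaller CH2Ar group on C4. The step needs site selectivity for C2–H over hydride migration from C4 and over attack on the C7 arene; C2–H is activated by both O1 and the 4-alkoxyaryl ring, the bulky ligands and low temperature disfavour the hydride shift, and the tosylate lowers the nucleophilicity of the other arene. The benzyl ether and the tert-butyl ester are spectators, and the ester descriptor 3R corresponds to 3S in the target because only the priorities change on reduction.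

Step 9
Reactants: 17 tert-butyl (2R,3R,4S)-2-[4-(benzyloxy)-3-methoxyphenyl]-4-{3-methoxy-4-[(4-methylbenzenesulfonyl)oxy]benzyl}oxolane-3-carboxylate
Product: 19 [(2R,3S,4S)-2-[4-(benzyloxy)-3-methoxyphenyl]-4-(4-hydroxy-3-methoxybenzyl)oxolan-3-yl]methanol, via tosyl alcohol 18 (not isolated)
Conditions: LiAlH4 (2.5 equiv), THF, 0 °C → rt; H2O/aq. NaOH work-up; then KOH (5 equiv), MeOH–H2O, reflux
Reagents that add atoms: none
Why: Hydride reduction of the ester gives the C6 alcohol, and hydroxide attack at sulfur then releases the phenol; any tosylate already cleaved by LiAlH4 converges on the same product, and with the ester gone there is no enolisable centre or acyl group left for the hot base to attack.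

Step 10
Reactants: 19 [(2R,3S,4S)-2-[4-(benzyloxy)-3-methoxyphenyl]-4-(4-hydroxy-3-methoxybenzyl)oxolan-3-yl]methanol; 20 4-(benzyloxy)benzoic acid
Product: 21 [(2R,3S,4S)-2-[4-(benzyloxy)-3-methoxyphenyl]-4-(4-hydroxy-3-methoxybenzyl)oxolan-3-yl]methyl 4-(benzyloxy)benzoate
Conditions: 20 (1.2 equiv), PPh3 (1.3 equiv), DIAD (1.3 equiv), THF, 0 °C → rt
Reagents that add atoms: none
Why: Mitsunobu esterification; the primary C6 alcohol is activated as its alkoxyphosphonium ion and displaced by the carboxylate, the only component acidic enough to protonate the betaine, so the free phenol, which an acyl chloride would acylate first, should be left alone; no stereocentre is involved.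

Step 11
Reactants: 21 [(2R,3S,4S)-2-[4-(benzyloxy)-3-methoxyphenyl]-4-(4-hydroxy-3-methoxybenzyl)oxolan-3-yl]methyl 4-(benzyloxy)benzoate
Product: 22 agastinol ([(2R,3S,4S)-2-(4-hydroxy-3-methoxyphenyl)-4-(4-hydroxy-3-methoxybenzyl)oxolan-3-yl]methyl 4-hydroxybenzoate)
Conditions: H2 (1 atm), 10% Pd/C, EtOAc, rt, stopped as soon as 21 is consumed
Reagents that add atoms: none
Why: Hydrogenolysis of aryl benzyl ethers, which under neutral conditions in a non-protic solvent is much faster than cleavage of the dialkyl benzylic C2–O1 bond; the ester and the three stereocentres are not affected.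

## Compound list

1 | 3-(4-hydroxy-3-methoxyphenyl)propanoic acid | COc1cc(CCC(=O)O)ccc1O | starting material
2 | 3-{3-methoxy-4-[(4-methylbenzenesulfonyl)oxy]phenyl}propanoic acid | COc1cc(CCC(=O)O)ccc1OS(=O)(=O)c1ccc(C)cc1 | intermediate
3 | (4R)-4-benzyl-1,3-oxazolidin-2-one | O=C1N[C@H](Cc2ccccc2)CO1 | starting material
4 | mixed anhydride of 2 with pivalic acid (not isolated) | COc1cc(CCC(=O)OC(=O)C(C)(C)C)ccc1OS(=O)(=O)c1ccc(C)cc1 | intermediate
5 | (4R)-4-benzyl-3-(3-{3-methoxy-4-[(4-methylbenzenesulfonyl)oxy]phenyl}propanoyl)-1,3-oxazolidin-2-one | COc1cc(CCC(=O)N2C(=O)OC[C@H]2Cc2ccccc2)ccc1OS(=O)(=O)c1ccc(C)cc1 | intermediate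
6 | tert-butyl bromoacetate | CC(C)(C)OC(=O)CBr | starting material
7 | sodium (Z)-enolate of 5 (not isolated) | [Na+].[O-]/C(=C\Cc1ccc(OS(=O)(=O)c2ccc(C)cc2)c(OC)c1)N1C(=O)OC[C@H]1Cc1ccccc1 | intermediate
8 | tert-butyl (3S)-4-[(4R)-4-benzyl-2-oxo-1,3-oxazolidin-3-yl]-3-{3-methoxy-4-[(4-methylbenzenesulfonyl)oxy]benzyl}-4-oxobutanoate | CC(C)(C)OC(=O)C[C@@H](C(=O)N1C(=O)OC[C@H]1Cc1ccccc1)Cc1ccc(OS(=O)(=O)c2ccc(C)cc2)c(OC)c1 | intermediate
9 | tert-butyl (3S)-4-hydroxy-3-{3-methoxy-4-[(4-methylbenzenesulfonyl)oxy]benzyl}butanoate | CC(C)(C)OC(=O)C[C@@H](CO)Cc1ccc(OS(=O)(=O)c2ccc(C)cc2)c(OC)c1 | intermediate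
10 | [4-(benzyloxy)-3-methoxyphenyl]methanol | COc1cc(CO)ccc1OCc1ccccc1 | starting material
11 | 4-(benzyloxy)-3-methoxybenzyl 2,2,2-trichloroacetimidate | COc1cc(COC(=N)C(Cl)(Cl)Cl)ccc1OCc1ccccc1 | intermediate
12 | tert-butyl (3S)-4-{[4-(benzyloxy)-3-methoxybenzyl]oxy}-3-{3-methoxy-4-[(4-methylbenzenesulfonyl)oxy]benzyl}butanoate | CC(C)(C)OC(=O)C[C@@H](COCc1ccc(OCc2ccccc2)c(OC)c1)Cc1ccc(OS(=O)(=O)c2ccc(C)cc2)c(OC)c1 | intermediate
13 | lithium enolate of 12 (not isolated) | [Li+].[O-]C(OC(C)(C)C)=C[C@@H](COCc1ccc(OCc2ccccc2)c(OC)c1)Cc1ccc(OS(=O)(=O)c2ccc(C)cc2)c(OC)c1 | intermediate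
14 | tert-butyl (3S)-4-{[4-(benzyloxy)-3-methoxybenzyl]oxy}-3-{3-methoxy-4-[(4-methylbenzenesulfonyl)oxy]benzyl}-2-(trifluoroacetyl)butanoate, C2 epimers (not isolated) | CC(C)(C)OC(=O)C(C(=O)C(F)(F)F)[C@@H](COCc1ccc(OCc2ccccc2)c(OC)c1)Cc1ccc(OS(=O)(=O)c2ccc(C)cc2)c(OC)c1 | intermediate
15 | tert-butyl (3S)-4-{[4-(benzyloxy)-3-methoxybenzyl]oxy}-2-diazo-3-{3-methoxy-4-[(4-methylbenzenesulfonyl)oxy]benzyl}butanoate | CC(C)(C)OC(=O)C(=[N+]=[N-])[C@@H](COCc1ccc(OCc2ccccc2)c(OC)c1)Cc1ccc(OS(=O)(=O)c2ccc(C)cc2)c(OC)c1 | intermediate
16 | tert-butyl (2R,4S)-2-[4-(benzyloxy)-3-methoxyphenyl]-4-{3-methoxy-4-[(4-methylbenzenesulfonyl)oxy]benzyl}oxolane-3-carboxylate, C3 epimers as formed by the insertion (not isolated) | COc1cc(C[C@@H]2CO[C@@H](c3ccc(OCc4ccccc4)c(OC)c3)C2C(=O)OC(C)(C)C)ccc1OS(=O)(=O)c1ccc(C)cc1 | intermediate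
17 | tert-butyl (2R,3R,4S)-2-[4-(benzyloxy)-3-methoxyphenyl]-4-{3-methoxy-4-[(4-methylbenzenesulfonyl)oxy]benzyl}oxolane-3-carboxylate | COc1cc(C[C@@H]2CO[C@@H](c3ccc(OCc4ccccc4)c(OC)c3)[C@@H]2C(=O)OC(C)(C)C)ccc1OS(=O)(=O)c1ccc(C)cc1 | intermediate
18 | [(2R,3S,4S)-2-[4-(benzyloxy)-3-methoxyphenyl]-4-{3-methoxy-4-[(4-methylbenzenesulfonyl)oxy]benzyl}oxolan-3-yl]methanol (not isolated) | COc1cc(C[C@@H]2CO[C@@H](c3ccc(OCc4ccccc4)c(OC)c3)[C@@H]2CO)ccc1OS(=O)(=O)c1ccc(C)cc1 | intermediate
19 | [(2R,3S,4S)-2-[4-(benzyloxy)-3-methoxyphenyl]-4-(4-hydroxy-3-methoxybenzyl)oxolan-3-yl]methanol | COc1cc(C[C@@H]2CO[C@@H](c3ccc(OCc4ccccc4)c(OC)c3)[C@@H]2CO)ccc1O | intermediate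
20 | 4-(benzyloxy)benzoic acid | O=C(O)c1ccc(OCc2ccccc2)cc1 | starting material
21 | [(2R,3S,4S)-2-[4-(benzyloxy)-3-methoxyphenyl]-4-(4-hydroxy-3-methoxybenzyl)oxolan-3-yl]methyl 4-(benzyloxy)benzoate | COc1cc(C[C@@H]2CO[C@@H](c3ccc(OCc4ccccc4)c(OC)c3)[C@@H]2COC(=O)c2ccc(OCc3ccccc3)cc2)ccc1O | intermediate
22 | agastinol, [(2R,3S,4S)-2-(4-hydroxy-3-methoxyphenyl)-4-(4-hydroxy-3-methoxybenzyl)oxolan-3-yl]methyl 4-hydroxybenzoate | COc1cc(C[C@@H]2CO[C@@H](c3ccc(O)c(OC)c3)[C@@H]2COC(=O)c2ccc(O)cc2)ccc1O | target

## Step count and least certain steps

Total step count: 11. Longest linear sequence: 10 steps (1 → 2 → 5 → 8 → 9 → 12 → 15 → 17 → 19 → 21 → 22, steps 1–4 and 6–11). Step 5 is a one-step side branch from 10.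

**Step 8 (key step).** Four processes can divert it.
- Hydride migration from C4 to the carbene carbon is intrinsically fast for α-alkyl carbenes and would give an achiral enoate.
- Electrophilic attack of the carbene on the C7 arene is possible at the position para to the methoxy group. The tosylate sits meta to that position and only attenuates it.
- The two diastereotopic C2–H bonds may be poorly discriminated if the chiral ligand sphere opposes the bias from C4. The antipodal catalyst Rh2(R-PTTL)4 or the achiral Rh2(O2CCPh3)4 would be tried first in that case.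
- In the base operation, β-elimination of O1 from the ester enolate followed by re-addition would let C2 drift towards the all-trans ring. The C3 equilibrium may also lie less far on the desired side than hoped, since each C3 epimer of a 2,4-trans ring has one cis contact. If the insertion itself turns out to favour the desired epimer more strongly than equilibrium does, the base treatment would be confined to the separated minor epimer.

Fallback: this sets out from 9 and abandons the carbene. Acid-catalysed lactonisation of 9 (TsOH cat., toluene, 60 °C) should give (4S)-4-{3-methoxy-4-[(4-methylbenzenesulfonyl)oxy]benzyl}oxolan-2-one F1. Its lithium enolate (LiN(SiMe3)2, THF, −78 °C) is added to 4-(benzyloxy)-3-methoxybenzaldehyde (A3, purchasable) anti to the C4 substituent, giving the trans aldol lactone (3R,4S)-3-{[4-(benzyloxy)-3-methoxyphenyl](hydroxy)methyl}-4-{3-methoxy-4-[(4-methylbenzenesulfonyl)oxy]benzyl}oxolan-2-one F2 as carbinol epimers. LiAlH4 at 0 °C reduces the lactone to (2S,3S)-2-{[4-(benzyloxy)-3-methoxyphenyl](hydroxy)methyl}-3-{3-methoxy-4-[(4-methylbenzenesulfonyl)oxy]benzyl}butane-1,4-diol F3. Catalytic camphorsulfonic acid in CH2Cl2 then ionises the benzylic carbinol, and the C5 hydroxyl closes the oxolane with the aryl group anti to both ring substituents. The trans lactone translates into the 3,4-cis ring. The sequence comes back to the route at 18, which is carried through the KOH operation of step 9 to 19; any material that has lost its tosylate arrives at 19 directly.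

**Step 7.** C-trifluoroacetylation of the hindered, β-branched ester enolate may be incomplete, or the trifluoroacetyl group may be lost by retro-Claisen cleavage before diazo transfer, returning 12. Fallback from 12: azide transfer to the potassium enolate (KN(SiMe3)2, THF, −78 °C; 2,4,6-triisopropylbenzenesulfonyl azide; AcOH quench) gives tert-butyl (3S)-2-azido-4-{[4-(benzyloxy)-3-methoxybenzyl]oxy}-3-{3-methoxy-4-[(4-methylbenzenesulfonyl)oxy]benzyl}butanoate F4 as C2 epimers. Phosphine-mediated conversion of the azide into the diazo group (N-succinimidyl 3-(diphenylphosphino)propanoate, THF–H2O, then NaHCO3) through an acyl triazene then comes back to the route at 15.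

**Step 6.** Acid-promoted lactonisation of 9 with loss of the tert-butyl group, or rearrangement of the labile imidate 11 to its N-benzyl amide, may outrun etherification. Fallback from 10: PBr3 in Et2O at 0 °C gives 1-(benzyloxy)-4-(bromomethyl)-2-methoxybenzene F5, and 9 is alkylated with it under silver oxide mediation (Ag2O, CH2Cl2, 4 Å sieves, rt), which needs neither free alkoxide nor acid. This comes back to the route at 12.

**Step 10.** The activated C6 alcohol may alkylate the free phenol of another molecule (ether formation and oligomers), or some acyl group may reach the phenol. Fallback from 19: both hydroxyls are acylated with 20 (2.6 equiv, EDC·HCl, DMAP, CH2Cl2) to the bis[4-(benzyloxy)benzoate] of 19, F6. The far more reactive aryl ester is then aminolysed selectively with pyrrolidine in THF at 0 °C. This comes back to the route at 21.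

**Step 11.** Over-reduction by hydrogenolysis of the benzylic C2–O1 bond would open the ring, and it becomes easier once the para oxygen of that arene is a free phenol. Fallback from 19, without hydrogen: nucleophilic debenzylation with NaSEt in DMF at 80 °C (benzyl reacts much faster than methyl in SN2 cleavage) gives (2R,3S,4S)-lariciresinol F7. A Mitsunobu esterification of its C6 alcohol with unprotected 4-hydroxybenzoic acid (PPh3, DIAD, THF), in which only the carboxylic acid is acidic enough to act as pronucleophile, then comes back to the route at 22.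

## Further compounds

F1 | step 8 | (4S)-4-{3-methoxy-4-[(4-methylbenzenesulfonyl)oxy]benzyl}oxolan-2-one | COc1cc(C[C@@H]2COC(=O)C2)ccc1OS(=O)(=O)c1ccc(C)cc1
F2 | step 8 | (3R,4S)-3-{[4-(benzyloxy)-3-methoxyphenyl](hydroxy)methyl}-4-{3-methoxy-4-[(4-methylbenzenesulfonyl)oxy]benzyl}oxolan-2-one, carbinol epimers | COc1cc(C[C@@H]2COC(=O)[C@H]2C(O)c2ccc(OCc3ccccc3)c(OC)c2)ccc1OS(=O)(=O)c1ccc(C)cc1
F3 | step 8 | (2S,3S)-2-{[4-(benzyloxy)-3-methoxyphenyl](hydroxy)methyl}-3-{3-methoxy-4-[(4-methylbenzenesulfonyl)oxy]benzyl}butane-1,4-diol, carbinol epimers | COc1cc(C[C@H](CO)[C@@H](CO)C(O)c2ccc(OCc3ccccc3)c(OC)c2)ccc1OS(=O)(=O)c1ccc(C)cc1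
F4 | step 7 | tert-butyl (3S)-2-azido-4-{[4-(benzyloxy)-3-methoxybenzyl]oxy}-3-{3-methoxy-4-[(4-methylbenzenesulfonyl)oxy]benzyl}butanoate, C2 epimers | CC(C)(C)OC(=O)C(N=[N+]=[N-])[C@@H](COCc1ccc(OCc2ccccc2)c(OC)c1)Cc1ccc(OS(=O)(=O)c2ccc(C)cc2)c(OC)c1
F5 | step 6 | 1-(benzyloxy)-4-(bromomethyl)-2-methoxybenzene | COc1cc(CBr)ccc1OCc1ccccc1
F6 | step 10 | bis[4-(benzyloxy)benzoate] of 19 (C6 alcohol and phenol both acylated) | COc1cc(C[C@@H]2CO[C@@H](c3ccc(OCc4ccccc4)c(OC)c3)[C@@H]2COC(=O)c2ccc(OCc3ccccc3)cc2)ccc1OC(=O)c1ccc(OCc2ccccc2)cc1
F7 | step 11 | (2R,3S,4S)-lariciresinol, 4-[(2R,3S,4S)-4-(4-hydroxy-3-methoxybenzyl)-3-(hydroxymethyl)oxolan-2-yl]-2-methoxyphenol | COc1cc(C[C@@H]2CO[C@@H](c3ccc(O)c(OC)c3)[C@@H]2CO)ccc1O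
A1 | alternative 1 | (4S,5R)-4-(4-acetoxy-3-methoxyphenyl)-5-[(E)-3-(4-acetoxy-3-methoxyphenyl)prop-1-enyl]-1,3-dioxolane | CC(=O)Oc1ccc(cc1OC)[C@@H]2OCO[C@@H]2/C=C/Cc1ccc(OC(C)=O)c(OC)c1
A2 | alternative 1 | (2R,3R,4S)-2-(4-acetoxy-3-methoxyphenyl)-4-(4-acetoxy-3-methoxybenzyl)oxolane-3-carbaldehyde | COc1cc(C[C@@H]2CO[C@@H](c3ccc(OC(C)=O)c(OC)c3)[C@@H]2C=O)ccc1OC(C)=O
A3 | alternative 2 | 4-(benzyloxy)-3-methoxybenzaldehyde | COc1cc(C=O)ccc1OCc1ccccc1
A4 | alternative 2 | (2R,3S)-2-[4-(benzyloxy)-3-methoxyphenyl]-4-methylideneoxolane-3-carbonitrile | C=C1CO[C@@H](c2ccc(OCc3ccccc3)c(OC)c2)[C@@H]1C#N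
A5 | alternative 3 | (3S)-3-[4-(benzyloxy)-3-methoxyphenyl]-2-iodo-3-(prop-2-enyloxy)propyl 4-(benzyloxy)benzoate, C2 epimers | C=CCO[C@@H](c1ccc(OCc2ccccc2)c(OC)c1)C(I)COC(=O)c1ccc(OCc2ccccc2)cc1
A6 | alternative 3 | 1-(benzyloxy)-4-bromo-2-methoxybenzene | COc1cc(Br)ccc1OCc1ccccc1
A7 | alternative 3 | tri-O-benzylagastinol | COc1cc(C[C@@H]2CO[C@@H](c3ccc(OCc4ccccc4)c(OC)c3)[C@@H]2COC(=O)c2ccc(OCc3ccccc3)cc2)ccc1OCc1ccccc1
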